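(Readings and results are simulated with constants of no real substance; scatter was added.)

The pitfall is to read the product excess as the catalyst's fixed preference and pool it over a run.

- dusk: left-handed substrate 20 mM; right-handed substrate 20 mM; partner 0.50 equiv (fed, over 1.5 h); precatalyst 5 mol%; run made earlier
- flask: left-handed substrate 20 mM; partner 1.00 equiv (fed, over 1.5 h); precatalyst 5 mol%; right-handed substrate 20 mM; time 50 h

dusk run (percent of the left-handed substrate and right-handed substrate together charged)

| time / h | left-handed product / % | right-handed product / % | left-handed substrate / % |
|---|---|---|---|
| 1.50 | 2.9 | 0 | 49.6 |
| 3.00 | 1.5 | 2.5 | 47.0 |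
| 5.00 | 4.6 | 0.6 | 44.7 |
| 6.00 | 4.3 | 2.5 | 42.1 |
| 8.00 | 5.3 | 1.9 | 40.1 |
| 10.0 | 4.5 | 2.4 | 41.0 |

(each reading ± 1 percentage point)

- free catalyst is single-handed; left-handed substrate and right-handed substrate are mirror images of each other, charged as a racemate, each of them at the stated concentration
- an excess is below zero if the other one leads

* excess of left-handed product over right-handed product in the product at 2.5 h
* excess of left-handed product over right-handed product in the product at 50 h
* part of the left-handed substrate and right-handed substrate charged together that has reacted at 50 h

1. The bench rule says an excess, once made, stays. Applied to the dusk run, the pooled readings give 40.0%.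

2. A balance tests this. From 6.00 h on, the dusk run has lost 8.93% as left-handed substrate, more than the 6.97% of both products together. Left-handed substrate can therefore pay for the right-handed product too, so I infer that right-handed product, 2.27%, arises from left-handed product by inversion (racemisation).

3. Treat that as a small correction. The mean difference of the products over the dusk run is 2.20%. Acting until 8.00 h, it gives an inversion constant k = 0.129 h⁻¹. The excess falls at 2k, so h = ln(2)/2k = 2.69 h is the excess half-life, the time in which a finished product's excess halves. It is a rough reading, given a scatter of 1 percentage point.

4. The rule holds while t/h is small, but ta/h is already 0.929 and t/h at 50 h is 18.6. My reckoning, without assuming how the making runs in time: if product is formed with a complete excess, the newest product at 2.5 h keeps it and product from the very start keeps 52.5%, so the excess lies between these two. At 50 h I expect about zero.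

5. The forecast gives 40%, 40% and 15%, holding that “the data are too noisy to show drift”. My excesses differ from it; I reckoned no reacted part.

6. The flask gives 74.4%, 0% and 18.6%.

    free catalyst + left-handed substrate ⇌ catalyst intermediate A (K = 1000 M⁻¹, k = 38000 M⁻¹ h⁻¹)
    free catalyst + right-handed substrate ⇌ catalyst intermediate B (K = 23.0 M⁻¹, k = 3470 M⁻¹ h⁻¹)
    partner + catalyst intermediate A → free catalyst + left-handed product (k = 633 M⁻¹ h⁻¹)
    partner + catalyst intermediate B → free catalyst + right-handed product (k = 18.9 M⁻¹ h⁻¹)
    left-handed product ⇌ right-handed product (k = 0.215 h⁻¹)
    2 partner → self-condensation product (k = 15.5 M⁻¹ h⁻¹)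
    partner + precatalyst → free catalyst + spent reagent (k = 10.3 M⁻¹ h⁻¹)

In the flask, the half-life of left-handed product by the forward inversion step alone, 3.2 h, is short against 50 h, and the products stand level at 8.82% and 8.82%, with 8.81% net through inversion against 0.0511% through binding of right-handed substrate. My reading of h put 18.6 spans into 50 h, and the excess of the flask there stands at 0%. In the neighbour flask with 1.70 equiv of partner, h holds no partner, so it again gives between 52.5% and a complete excess at 2.5 h and about zero at 50 h; computed, 72.6% and 0%.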